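## Retrosynthetic overview
1. Target 34 is cut last at C11–C12. A Ni/Cr coupling joins ring A aldehyde 14 (fragment 1) to ring B vinyl iodide 32 (fragment 2). This step releases the only free hydroxyl, so both acetates go on early and C11–OH is never protected.
2. Key step: each 4-pyranone is closed through its ring C–O bond, next to an intact stereocentre. Ring A forms first (step 7, O–C3 closure of chlorovinyl diketone 12 with loss of HCl, new). Ring B forms second (step 19, cyclodehydration of triketone 31).
3. 12 comes from two boron aldols. Pentan-3-one 1 adds to Roche-derived aldehyde 6 (sets C8, C9). Ketone 9 then adds to chloroenal 3, itself made from pentan-3-one.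
4. 31 comes from the enolate of ketone 23 (C14 set by an allenylzinc addition) and β-lactone 28 (C20, C21 set by the proline self-aldol of propanal).

Assumption and notation: the backbone is numbered C1–C23 from the ethyl group on ring A (ring A = C3–C7, ring B = C15–C19; target = 8R,9R,10S,11S,12E,14R,20S,21S). Stereocentres that are erased later are carried as mixtures and written without descriptors.

## Fragment 1 (ring A aldehyde 14)

Step 1
Reactants: 1 pentan-3-one
Product: 3 (E/Z)-3-chloro-2-methylpent-2-enal, via chlorovinyl iminium salt 2 (not isolated)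
Conditions: POCl3 (2.5 equiv), DMF (3 equiv), 0 to 55 °C; then ice, aq NaOAc
Reagents that add atoms: N,N-dimethylformamide CN(C)C=O; phosphoryl chloride O=P(Cl)(Cl)Cl; water O
Why: Vilsmeier–Haack–Arnold chloroformylation of an enolisable ketone gives the β-chloroenal, a 2-methyl-3-oxopentanal equivalent at the right oxidation level, and its alkene geometry does not matter because C3 and C4 end up in the ring.

Step 2
Reactants: 4 methyl (S)-3-hydroxy-2-methylpropanoate
Product: 5 methyl (S)-2-methyl-3-(triethylsilyloxy)propanoate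
Conditions: TESCl, imidazole, CH2Cl2, 0 °C to rt
Reagents that add atoms: chlorotriethylsilane CC[Si](Cl)(CC)CC
Why: Standard silylation of a primary alcohol; the C10 stereocentre (S) comes from the chiral pool and is not touched.

Step 3
Reactants: 5 methyl (S)-2-methyl-3-(triethylsilyloxy)propanoate
Product: 6 (S)-2-methyl-3-(triethylsilyloxy)propanal
Conditions: iBu2AlH (1.05 equiv), CH2Cl2, −78 °C; aq potassium sodium tartrate
Reagents that add atoms: none
Why: Low-temperature iBu2AlH half-reduction of the ester stops at the aluminium hemiacetal and gives the aldehyde without epimerisation when it is used at once.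

Step 4
Reactants: 1 pentan-3-one; 6 (S)-2-methyl-3-(triethylsilyloxy)propanal
Product: 8 (4R,5R,6S)-5-hydroxy-4,6-dimethyl-7-(triethylsilyloxy)heptan-3-one, via E-boron enolate 7 (not isolated)
Conditions: (c-C6H11)2BCl, Et3N, Et2O, 0 °C; 6, −78 to −20 °C; then MeOH, pH 7 buffer, 30% H2O2, 0 °C
Reagents that add atoms: none
Why: Boron-mediated anti aldol in which the E enolate reacts through a chair transition state (C8/C9 anti) on the Felkin–Anh face of the α-methyl aldehyde (C9/C10 syn), so 8R and 9R are set from the 10S centre and minor isomers are removed by chromatography.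

Step 5
Reactants: 8 (4R,5R,6S)-5-hydroxy-4,6-dimethyl-7-(triethylsilyloxy)heptan-3-one
Product: 9 (2S,3R,4R)-2,4-dimethyl-5-oxo-1-(triethylsilyloxy)heptan-3-yl acetate
Conditions: Ac2O, pyridine, DMAP (cat.), CH2Cl2, 0 °C
Reagents that add atoms: acetic anhydride CC(=O)OC(C)=O
Why: Nucleophile-catalysed O-acylation places the C9 acetate with retention while no other hydroxyl exists.

Step 6
Reactants: 9 (2S,3R,4R)-2,4-dimethyl-5-oxo-1-(triethylsilyloxy)heptan-3-yl acetate; 3 (E/Z)-3-chloro-2-methylpent-2-enal
Product: 11 (2S,3R,4R)-9-chloro-7-hydroxy-2,4,6,8-tetramethyl-5-oxo-1-(triethylsilyloxy)undec-8-en-3-yl acetate (mixture at C6 and C7 and at the alkene), via boron enolate 10 (not isolated)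
Conditions: (c-C6H11)2BCl, Et3N, Et2O, 0 °C; 3, −78 to 0 °C; then MeOH, pH 7 buffer, 30% H2O2, 0 °C
Reagents that add atoms: none
Why: Boron aldol with amine-mediated enolisation on the unhindered CH2 side only, so C8 and the β-acetate are untouched, and 1,2-addition to the enal builds the backbone C5–C6 bond with two new stereocentres that step 7 erases.

Step 7
Reactants: 11 (2S,3R,4R)-9-chloro-7-hydroxy-2,4,6,8-tetramethyl-5-oxo-1-(triethylsilyloxy)undec-8-en-3-yl acetate
Product: 13 (2S,3R,4R)-4-(6-ethyl-3,5-dimethyl-4-oxo-4H-pyran-2-yl)-2-methyl-1-(triethylsilyloxy)pentan-3-yl acetate, via chlorovinyl diketone 12 (not isolated)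
Conditions: Dess–Martin periodinane (1.5 equiv), NaHCO3 (6 equiv), CH2Cl2, 0 °C to rt, then 35 °C, same flask
Reagents that add atoms: none
Why: Proposed new method: Dess–Martin oxidation unmasks 2-methyl-1,3-diketone 12, whose enol is a 1-oxatriene that closes from the C7 oxygen onto C3 (oxa-6π electrocyclisation, equivalent to intramolecular addition–elimination at the β-chloroenone carbon) and then loses HCl to NaHCO3 to give the 4-pyranone, so the ring C–O bond forms without acid, strong base or a dehydrating agent and neither C8 nor the β-acetate meets enolising conditions; the closest known reaction types are cyclodehydration of 1,3,5-triketones to 4-pyranones and nucleophilic vinylic substitution of β-chlorovinyl ketones by oxygen nucleophiles, but to my knowledge an aldol/oxidation/dehydrochlorination annulation from a Vilsmeier chloroenal to a fully substituted 4-pyranone next to a stereocentre has not been shown.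

Step 8
Reactants: 13 (2S,3R,4R)-4-(6-ethyl-3,5-dimethyl-4-oxo-4H-pyran-2-yl)-2-methyl-1-(triethylsilyloxy)pentan-3-yl acetate
Product: 14 (2R,3S,4R)-4-(6-ethyl-3,5-dimethyl-4-oxo-4H-pyran-2-yl)-2-methyl-1-oxopentan-3-yl acetate
Conditions: (COCl)2, DMSO, CH2Cl2, −78 to −40 °C; Et3N, −78 to −20 °C; cold pH 7 quench; used at once
Reagents that add atoms: none
Why: Swern oxidation applied directly to the primary triethylsilyl ether, in which chlorodimethylsulfonium chloride desilylates the unhindered ether to the alkoxysulfonium salt that collapses to the aldehyde, saving a separate deprotection while the cold amine step spares C10 and the β-acetate.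

## Fragment 2 (ring B vinyl iodide 32)

Step 9
Reactants: 15 pent-3-yn-2-one
Product: 16 (S)-pent-3-yn-2-ol
Conditions: RuCl[(S,S)-TsDPEN](p-cymene) (0.5 mol %), 2-propanol, rt
Reagents that add atoms: none
Why: Noyori asymmetric transfer hydrogenation of an alkynyl methyl ketone, where the (S,S) catalyst delivers hydride to one face and gives the S propargylic alcohol in high ee.

Step 10
Reactants: 16 (S)-pent-3-yn-2-ol
Product: 17 (S)-pent-3-yn-2-yl methanesulfonate
Conditions: MsCl, Et3N, CH2Cl2, −78 to 0 °C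
Reagents that add atoms: methanesulfonyl chloride CS(=O)(=O)Cl
Why: O-Sulfonylation does not touch the C–O bond, so the configuration is retained.

Step 11
Reactants: 17 (S)-pent-3-yn-2-yl methanesulfonate; 18 propanal
Product: 20 (3S,4R)-4-methylhept-5-yn-3-ol, via allenylzinc 19 (not isolated)
Conditions: Pd(OAc)2 (5 mol %), PPh3 (5 mol %), Et2Zn (3 equiv), THF, −78 to −20 °C
Reagents that add atoms: none
Why: Marshall allenylzinc addition in which zerovalent palladium displaces the mesylate anti (SN2'), Et2Zn transmetalates with retention and 19 adds to propanal through a cyclic SE2' transition state, so the aldehyde carbon replaces the mesylate with net inversion (C14 = R, anti adduct major), and the carbinol centre is erased in step 13.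

Step 12
Reactants: 20 (3S,4R)-4-methylhept-5-yn-3-ol
Product: 22 (3S,4R,5E)-6-iodo-4-methylhept-5-en-3-ol, via alkenylzirconocene 21 (not isolated)
Conditions: Cp2ZrHCl (3 equiv), THF, rt to 40 °C; then I2, 0 °C
Reagents that add atoms: iodine II
Why: Hydrozirconation–iodination, where syn addition of Zr–H places zirconium on the less hindered methyl-bearing alkyne carbon and iodinolysis proceeds with retention to give the E vinyl iodide.

Step 13
Reactants: 22 (3S,4R,5E)-6-iodo-4-methylhept-5-en-3-ol
Product: 23 (4R,5E)-6-iodo-4-methylhept-5-en-3-one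
Conditions: Dess–Martin periodinane, NaHCO3, CH2Cl2, 0 °C to rt
Reagents that add atoms: none
Why: Buffered Dess–Martin oxidation gives the β,γ-unsaturated ketone without moving the alkene or touching C14.

Step 14
Reactants: 18 propanal (two molecules)
Product: 24 (2S,3S)-3-hydroxy-2-methylpentanal
Conditions: L-proline (10 mol %), DMF, 4 °C
Reagents that add atoms: none
Why: Proline-catalysed direct self-aldol of propanal (enamine catalysis, hydrogen-bonded chair transition state) gives the anti (2S,3S) aldol in about 4:1 dr and high ee, which sets C20 and C21, and the syn isomer is removed by chromatography here and at 28.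

Step 15
Reactants: 24 (2S,3S)-3-hydroxy-2-methylpentanal
Product: 25 (2S,3S)-2-methyl-1-oxopentan-3-yl acetate
Conditions: Ac2O, pyridine, CH2Cl2, 0 °C (no DMAP)
Reagents that add atoms: acetic anhydride CC(=O)OC(C)=O
Why: O-Acetylation with retention at C21, kept cold and free of strong base so that the β-acetoxy aldehyde does not eliminate.

Step 16
Reactants: 25 (2S,3S)-2-methyl-1-oxopentan-3-yl acetate; 26 propanoyl chloride
Product: 28 (2S,3S)-2-(3-methyl-4-oxooxetan-2-yl)pentan-3-yl acetate (cis lactone), via methylketene 27 (not isolated)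
Conditions: iPr2NEt, O-trimethylsilylquinidine (15 mol %), LiI, CH2Cl2/Et2O, −78 °C
Reagents that add atoms: none
Why: Acyl halide–aldehyde cyclocondensation (the alkaloid-bound methylketene enolate adds to the LiI-activated aldehyde and lactonises, a formal [2+2]) adds C17–C18 as a strained acyl donor whose two new stereocentres are erased later.

Step 17
Reactants: 23 (4R,5E)-6-iodo-4-methylhept-5-en-3-one; 28 (2S,3S)-2-(3-methyl-4-oxooxetan-2-yl)pentan-3-yl acetate
Product: 30 (3S,4R,10R,11E)-5-hydroxy-12-iodo-4,6,8,10-tetramethyl-7,9-dioxotridec-11-en-3-yl acetate (mixture at C5 and C6 and C8), via lithium enolate 29 (not isolated)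
Conditions: LiN(iPr)2 (1.05 equiv), THF, −78 °C, 20 min; 28, −78 to −50 °C; AcOH quench at −78 °C
Reagents that add atoms: none
Why: Claisen-type C-acylation in which kinetic deprotonation takes the CH2 side because allylic 1,3-strain holds the C14–H bond in the alkene plane, the strained lactone acylates the enolate by acyl C–O cleavage, and the freed C19 alkoxide is protonated at once by the new β-diketone so the acetate does not migrate.

Step 18
Reactants: 30 (3S,4R,10R,11E)-5-hydroxy-12-iodo-4,6,8,10-tetramethyl-7,9-dioxotridec-11-en-3-yl acetate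
Product: 31 (3S,4S,10R,11E)-12-iodo-4,6,8,10-tetramethyl-5,7,9-trioxotridec-11-en-3-yl acetate
Conditions: Dess–Martin periodinane, NaHCO3, CH2Cl2, 0 °C to rt
Reagents that add atoms: none
Why: Dess–Martin oxidation of the C19 carbinol gives the 1,3,5-triketone (keto/enol mixture) under neutral conditions.

Step 19
Reactants: 31 (3S,4S,10R,11E)-12-iodo-4,6,8,10-tetramethyl-5,7,9-trioxotridec-11-en-3-yl acetate
Product: 32 (2S,3S)-2-{6-[(2R,3E)-4-iodopent-3-en-2-yl]-3,5-dimethyl-4-oxo-4H-pyran-2-yl}pentan-3-yl acetate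
Conditions: PPh3, CCl4, THF, rt
Reagents that add atoms: none
Why: Phosphonium-mediated (Appel-type) cyclodehydration of a 1,3,5-triketone, in which one enol oxygen is activated as its oxyphosphonium salt and the distal enol oxygen closes the ring B C–O bond with loss of Ph3PO, under conditions known to spare stereocentres next to the new pyranone (C14, C20).

## Union

Step 20
Reactants: 14 (2R,3S,4R)-4-(6-ethyl-3,5-dimethyl-4-oxo-4H-pyran-2-yl)-2-methyl-1-oxopentan-3-yl acetate; 32 (2S,3S)-2-{6-[(2R,3E)-4-iodopent-3-en-2-yl]-3,5-dimethyl-4-oxo-4H-pyran-2-yl}pentan-3-yl acetate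
Product: 34 CNP0282134.1, via alkenylchromium 33 (not isolated)
Conditions: CrCl2 (8 equiv), NiCl2 (2 mol %), DMSO/THF, rt
Reagents that add atoms: none
Why: Nozaki–Hiyama–Kishi coupling, where nickel-catalysed formation of 33 keeps the E geometry and chemoselective addition to the aldehyde (esters and pyranones untouched) along the Felkin–Anh trajectory should favour the 10,11-syn (11S) allylic alcohol, with the minor epimer separated.

## Compound list
1 | pentan-3-one | CCC(=O)CC | starting material
2 | N-(3-chloro-2-methylpent-2-enylidene)-N-methylmethanaminium dichlorophosphate | CCC(Cl)=C(C)C=[N+](C)C.[O-]P(Cl)(Cl)=O | intermediate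
3 | (E/Z)-3-chloro-2-methylpent-2-enal | CCC(Cl)=C(C)C=O | intermediate
4 | methyl (S)-3-hydroxy-2-methylpropanoate | COC(=O)[C@@H](C)CO | starting material
5 | methyl (S)-2-methyl-3-(triethylsilyloxy)propanoate | COC(=O)[C@@H](C)CO[Si](CC)(CC)CC | intermediate
6 | (S)-2-methyl-3-(triethylsilyloxy)propanal | O=C[C@@H](C)CO[Si](CC)(CC)CC | intermediate
7 | (E)-pent-2-en-3-yl dicyclohexylborinate | C/C=C(/OB(C1CCCCC1)C1CCCCC1)CC | intermediate
8 | (4R,5R,6S)-5-hydroxy-4,6-dimethyl-7-(triethylsilyloxy)heptan-3-one | CCC(=O)[C@H](C)[C@H](O)[C@@H](C)CO[Si](CC)(CC)CC | intermediate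
9 | (2S,3R,4R)-2,4-dimethyl-5-oxo-1-(triethylsilyloxy)heptan-3-yl acetate | CCC(=O)[C@H](C)[C@H](OC(C)=O)[C@@H](C)CO[Si](CC)(CC)CC | intermediate
10 | E dicyclohexylboron enolate of 9 (enolised towards C6) | C/C=C(/OB(C1CCCCC1)C1CCCCC1)[C@H](C)[C@H](OC(C)=O)[C@@H](C)CO[Si](CC)(CC)CC | intermediate
11 | (2S,3R,4R)-9-chloro-7-hydroxy-2,4,6,8-tetramethyl-5-oxo-1-(triethylsilyloxy)undec-8-en-3-yl acetate (C6, C7 and alkene: mixtures) | CCC(Cl)=C(C)C(O)C(C)C(=O)[C@H](C)[C@H](OC(C)=O)[C@@H](C)CO[Si](CC)(CC)CC | intermediate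
12 | (2S,3R,4R)-9-chloro-2,4,6,8-tetramethyl-5,7-dioxo-1-(triethylsilyloxy)undec-8-en-3-yl acetate | CCC(Cl)=C(C)C(=O)C(C)C(=O)[C@H](C)[C@H](OC(C)=O)[C@@H](C)CO[Si](CC)(CC)CC | intermediate
13 | (2S,3R,4R)-4-(6-ethyl-3,5-dimethyl-4-oxo-4H-pyran-2-yl)-2-methyl-1-(triethylsilyloxy)pentan-3-yl acetate | CCc1oc([C@H](C)[C@H](OC(C)=O)[C@@H](C)CO[Si](CC)(CC)CC)c(C)c(=O)c1C | intermediate
14 | (2R,3S,4R)-4-(6-ethyl-3,5-dimethyl-4-oxo-4H-pyran-2-yl)-2-methyl-1-oxopentan-3-yl acetate | CCc1oc([C@H](C)[C@H](OC(C)=O)[C@@H](C)C=O)c(C)c(=O)c1C | intermediate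
15 | pent-3-yn-2-one | CC#CC(C)=O | starting material
16 | (S)-pent-3-yn-2-ol | CC#C[C@H](C)O | intermediate
17 | (S)-pent-3-yn-2-yl methanesulfonate | CC#C[C@H](C)OS(C)(=O)=O | intermediate
18 | propanal | CCC=O | starting material
19 | ethyl(penta-2,3-dien-2-yl)zinc, single allene enantiomer | CC[Zn]C(C)=[C@@]=C(C)[H] | intermediate
20 | (3S,4R)-4-methylhept-5-yn-3-ol | CC#C[C@@H](C)[C@H](CC)O | intermediate
21 | O,C-bis(chlorozirconocene) derivative of 20 (E alkenyl, Zr on the methyl-bearing carbon) | Cl[Zr](C1C=CC=C1)(C1C=CC=C1)/C(C)=C/[C@@H](C)[C@H](CC)O[Zr](Cl)(C1C=CC=C1)C1C=CC=C1 | intermediate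
22 | (3S,4R,5E)-6-iodo-4-methylhept-5-en-3-ol | I/C(C)=C/[C@@H](C)[C@H](CC)O | intermediate
23 | (4R,5E)-6-iodo-4-methylhept-5-en-3-one | I/C(C)=C/[C@@H](C)C(=O)CC | intermediate
24 | (2S,3S)-3-hydroxy-2-methylpentanal | O=C[C@@H](C)[C@H](CC)O | intermediate
25 | (2S,3S)-2-methyl-1-oxopentan-3-yl acetate | O=C[C@@H](C)[C@H](CC)OC(C)=O | intermediate
26 | propanoyl chloride | CCC(=O)Cl | starting material
27 | methylketene (prop-1-en-1-one) | CC=C=O | intermediate
28 | (2S,3S)-2-(3-methyl-4-oxooxetan-2-yl)pentan-3-yl acetate (cis lactone, lactone centres not specified) | CC1C(=O)OC1[C@@H](C)[C@H](CC)OC(C)=O | intermediate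
29 | lithium enolate of 23 (enolised towards C16) | I/C(C)=C/[C@@H](C)C([O-])=CC.[Li+] | intermediate
30 | (3S,4R,10R,11E)-5-hydroxy-12-iodo-4,6,8,10-tetramethyl-7,9-dioxotridec-11-en-3-yl acetate (C5, C6, C8: mixtures) | I/C(C)=C/[C@@H](C)C(=O)C(C)C(=O)C(C)C(O)[C@@H](C)[C@H](CC)OC(C)=O | intermediate
31 | (3S,4S,10R,11E)-12-iodo-4,6,8,10-tetramethyl-5,7,9-trioxotridec-11-en-3-yl acetate | I/C(C)=C/[C@@H](C)C(=O)C(C)C(=O)C(C)C(=O)[C@@H](C)[C@H](CC)OC(C)=O | intermediate
32 | (2S,3S)-2-{6-[(2R,3E)-4-iodopent-3-en-2-yl]-3,5-dimethyl-4-oxo-4H-pyran-2-yl}pentan-3-yl acetate | I/C(C)=C/[C@@H](C)c1oc([C@@H](C)[C@H](CC)OC(C)=O)c(C)c(=O)c1C | intermediate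
33 | E alkenylchromium dichloride derived from 32 | Cl[Cr](Cl)/C(C)=C/[C@@H](C)c1oc([C@@H](C)[C@H](CC)OC(C)=O)c(C)c(=O)c1C | intermediate
34 | (2S,3S)-2-{6-[(2R,3E,5S,6S,7R,8R)-7-acetoxy-8-(6-ethyl-3,5-dimethyl-4-oxo-4H-pyran-2-yl)-5-hydroxy-4,6-dimethylnon-3-en-2-yl]-3,5-dimethyl-4-oxo-4H-pyran-2-yl}pentan-3-yl acetate (CNP0282134.1) | CCc1oc([C@H](C)[C@H](OC(C)=O)[C@@H](C)[C@H](O)/C(C)=C/[C@@H](C)c2oc([C@@H](C)[C@H](CC)OC(C)=O)c(C)c(=O)c2C)c(C)c(=O)c1C | target

## Step count and risks
Total step count: 20. Longest linear sequence: 9 steps (15 → 16 → 17 → 20 → 22 → 23 → 30 → 31 → 32 → 34). Fragment 1 needs 7 linear steps from 4 before the union.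

**Step 7 (the proposed new ring closure).** Diketone 12 may stall as the open chlorovinyl compound, hydrolyse, or lose acetic acid. The fallback uses known chemistry, sets out from 9 (with 24) and returns at 13.
- Aldol 24 is protected with 4-methoxybenzyl trichloroacetimidate and catalytic camphorsulfonic acid to give (2S,3S)-3-(4-methoxybenzyloxy)-2-methylpentanal F1.
- The boron enolate of 9 is added to it to give the hydroxy ketone PMB ether F2.
- Buffered DDQ frees the diol F3.
- Double Dess–Martin oxidation gives the open 1,3,5-triketone F4.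
- PPh3/CCl4 cyclodehydration, as in step 19, delivers 13.

**Step 17.** Competing deprotonation at C14 would cause racemisation or alkene migration, attack at the acetate is possible, and the hindered lactone may react slowly. The fallback avoids lithium bases, sets out from 23 and returns at 30.
- Boron aldol of 23 with propanal 18 gives the β-hydroxy ketone F5.
- Dess–Martin oxidation gives (6R,7E)-8-iodo-4,6-dimethylnon-7-ene-3,5-dione F6.
- TMSOTf/Et3N gives the 1,3-bis(trimethylsilyloxy)diene F7.
- BF3·OEt2-mediated vinylogous Mukaiyama aldol of its terminal carbon with aldehyde 25 gives 30.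

**Step 20.** Felkin control opposes the 1,3-effect of the β-acetate, so selectivity at C11 may be modest or reversed. Aldehyde 14 can also eliminate. The fallback sets out from 14 and 32 and returns at 34.
- The coupling is run without regard to selectivity, giving 34 together with the 11R epimer F8.
- The mixture is oxidised with buffered Dess–Martin periodinane to the C11 enone F9, which is handled cold and briefly.
- F9 is reduced under reagent control with 2-methyl-CBS-oxazaborolidine (enantiomer chosen for the 11S configuration) and catecholborane at −78 °C, the alkenyl arm acting as the large group, to give 34.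

## Further compounds
F1 | step 7 | (2S,3S)-3-(4-methoxybenzyloxy)-2-methylpentanal | O=C[C@@H](C)[C@H](CC)OCc1ccc(OC)cc1
F2 | step 7 | (2S,3R,4R,8R,9S)-7-hydroxy-9-(4-methoxybenzyloxy)-2,4,6,8-tetramethyl-5-oxo-1-(triethylsilyloxy)undecan-3-yl acetate (C6, C7 mixtures) | CC[C@H](OCc1ccc(OC)cc1)[C@H](C)C(O)C(C)C(=O)[C@H](C)[C@H](OC(C)=O)[C@@H](C)CO[Si](CC)(CC)CC
F3 | step 7 | 7,9-diol obtained from F2 by removal of the 4-methoxybenzyl group | CC[C@H](O)[C@H](C)C(O)C(C)C(=O)[C@H](C)[C@H](OC(C)=O)[C@@H](C)CO[Si](CC)(CC)CC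
F4 | step 7 | (2S,3R,4R)-2,4,6,8-tetramethyl-5,7,9-trioxo-1-(triethylsilyloxy)undecan-3-yl acetate | CCC(=O)C(C)C(=O)C(C)C(=O)[C@H](C)[C@H](OC(C)=O)[C@@H](C)CO[Si](CC)(CC)CC
F5 | step 17 | (6R,7E)-3-hydroxy-8-iodo-4,6-dimethylnon-7-en-5-one (C3, C4 mixtures) | I/C(C)=C/[C@@H](C)C(=O)C(C)C(O)CC
F6 | step 17 | (6R,7E)-8-iodo-4,6-dimethylnon-7-ene-3,5-dione | I/C(C)=C/[C@@H](C)C(=O)C(C)C(=O)CC
F7 | step 17 | bis(trimethylsilyl) dienol ether of F6 | I/C(C)=C/[C@@H](C)C(O[Si](C)(C)C)=C(C)C(O[Si](C)(C)C)=CC
F8 | step 20 | 11R epimer of 34 | CCc1oc([C@H](C)[C@H](OC(C)=O)[C@@H](C)[C@@H](O)/C(C)=C/[C@@H](C)c2oc([C@@H](C)[C@H](CC)OC(C)=O)c(C)c(=O)c2C)c(C)c(=O)c1C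
F9 | step 20 | C11 enone (11-oxo analogue of 34) | CCc1oc([C@H](C)[C@H](OC(C)=O)[C@@H](C)C(=O)/C(C)=C/[C@@H](C)c2oc([C@@H](C)[C@H](CC)OC(C)=O)c(C)c(=O)c2C)c(C)c(=O)c1C
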